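**Retrosynthetic overview**
- Last operations: the C8 methacrylate and the C10 acetate go on after both rings exist.
- Ring B (butenolide): ring-closing metathesis of a C6 2-(acetoxymethyl)acrylate onto the C7 exocyclic methylene; the C8 carbinol comes from CBS reduction of the C8 enone.
- Ring A (ten-membered carbocycle): ring-closing metathesis of a C5 vinyl and a C4 isopropenyl end, giving the Z C4=C5 alkene.
- C7–C8 bond: thioester–alkenylstannane ketone synthesis joining fragment 1 (C8–C10 and C1–C4; C10 set by a copper–bis(oxazoline) aldol on a 1,2-diketone) with fragment 2 (C5–C7; C6 set by lipase resolution).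
- Ring order: ring A first, then ring B.

Assumption: atom labels follow germacrane numbering (C1 ketone, C4=C5 ring alkene, C6 lactone carbinol, C7=C11 butenolide alkene, C8 methacrylate carbinol, C10 acetoxy carbon, C12 lactone carbonyl, C13 acetoxymethyl; target = 4Z,6R,8S,10S); the lipase follows the Kazlauskas rule and the copper aldol follows the pyruvate precedent.

**Route**

Step 1
Reactants: 1 3,3-dimethoxybutan-2-one; 2 3-bromo-2-methylprop-1-ene
Product: 4 2,2-dimethoxy-6-methylhept-6-en-3-one, via lithium enolate 3 (not isolated)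
Conditions: LiN(iPr)2, THF, −78 °C; then 2, −78 to 0 °C
Reagents that add atoms: none
Why: Kinetic enolate alkylation, in which the ketal blocks the other α-position so that only the methyl group is deprotonated and then allylated by SN2 displacement.

Step 2
Reactants: 4 2,2-dimethoxy-6-methylhept-6-en-3-one
Product: 5 6-methylhept-6-ene-2,3-dione
Conditions: TFA, H2O, CH2Cl2, 0 °C
Reagents that add atoms: water, O
Why: Acid-catalysed ketal hydrolysis frees the 1,2-diketone and is too mild to hydrate or shift the 1,1-disubstituted alkene.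

Step 3
Reactants: 6 S-ethyl ethanethioate
Product: 8 {[1-(ethylsulfanyl)ethenyl]oxy}(trimethyl)silane, via lithium thioester enolate 7 (not isolated)
Conditions: LiN(iPr)2, THF, −78 °C; then Me3SiCl
Reagents that add atoms: chlorotrimethylsilane, C[Si](C)(C)Cl
Why: O-silylation of the lithium thioester enolate gives the silyl ketene thioacetal (enol silane formation).

Step 4
Reactants: 5 6-methylhept-6-ene-2,3-dione; 8 {[1-(ethylsulfanyl)ethenyl]oxy}(trimethyl)silane
Product: 9 S-ethyl (3S)-3,7-dimethyl-4-oxo-3-[(trimethylsilyl)oxy]oct-7-enethioate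
Conditions: Cu(OTf)2 (10 mol %), (S,S)-tBu-box (11 mol %), THF, −78 °C
Reagents that add atoms: none
Why: Evans copper–bis(oxazoline) Mukaiyama aldol in which the chelated diketone is attacked at the less hindered methyl ketone carbonyl on the face left open by the ligand, setting C10 as S, with silyl transfer giving the tertiary silyl ether.

Step 5
Reactants: 10 ethynyl(trimethyl)silane; 11 prop-2-enal
Product: 13 rac-5-(trimethylsilyl)pent-1-en-4-yn-3-ol, via lithium acetylide 12 (not isolated)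
Conditions: n-BuLi, THF, −78 °C; then 11; H2O
Reagents that add atoms: none
Why: 1,2-Addition of a lithium acetylide to the enal gives the racemic alkynyl vinyl carbinol.

Step 6
Reactants: 13 rac-5-(trimethylsilyl)pent-1-en-4-yn-3-ol
Product: 14 (3R)-5-(trimethylsilyl)pent-1-en-4-yn-3-yl acetate
Conditions: Amano lipase PS, vinyl acetate, MTBE, rt, to ca. 50 % conversion
Reagents that add atoms: vinyl acetate, C=COC(C)=O
Why: Lipase-catalysed kinetic resolution by transesterification acetylates only the R alcohol (silylethynyl as the large group), which fixes the future C6 centre.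

Step 7
Reactants: 14 (3R)-5-(trimethylsilyl)pent-1-en-4-yn-3-yl acetate
Product: 15 (3R)-pent-1-en-4-yn-3-ol
Conditions: K2CO3, MeOH, 0 °C to rt
Reagents that add atoms: none
Why: Methanolysis removes the acetate (transesterification) and the alkynyl silyl group (protodesilylation) in one operation without touching the stereocentre.

Step 8
Reactants: 15 (3R)-pent-1-en-4-yn-3-ol
Product: 16 (3R)-2-(tributylstannyl)penta-1,4-dien-3-ol
Conditions: Bu3SnH, Mo(CO)3(CNtBu)3 (2 mol %), hydroquinone, THF, 55 °C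
Reagents that add atoms: tributyltin hydride, CCCC[SnH](CCCC)CCCC
Why: Molybdenum-catalysed hydrostannation puts tin on the alkyne carbon next to the carbinol (α-selective), giving the 1,1-disubstituted alkenylstannane.

Step 9
Reactants: 17 2-(bromomethyl)prop-2-enoic acid
Product: 18 2-[(acetyloxy)methyl]prop-2-enoic acid
Conditions: KOAc, AcOH, 80 °C
Reagents that add atoms: potassium acetate, CC(=O)[O-].[K+]
Why: Nucleophilic displacement of the allylic bromide by acetate (SN2 and SN2′ give the same product) supplies the C11–C13 unit with the C13 acetate in place.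

Step 10
Reactants: 9 S-ethyl (3S)-3,7-dimethyl-4-oxo-3-[(trimethylsilyl)oxy]oct-7-enethioate; 16 (3R)-2-(tributylstannyl)penta-1,4-dien-3-ol
Product: 19 (6S,10R)-10-hydroxy-2,6-dimethyl-9-methylidene-6-[(trimethylsilyl)oxy]dodeca-1,11-diene-5,8-dione
Conditions: Pd2(dba)3 (2.5 mol %), P(2-furyl)3, CuO2PPh2 (1.5 equiv), THF, 50 °C
Reagents that add atoms: none
Why: Liebeskind–Srogl ketone synthesis joins the thioester and the alkenylstannane under neutral conditions, so the C1 ketone, the free alcohol and both stereocentres are untouched.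

Step 11
Reactants: 19 (6S,10R)-10-hydroxy-2,6-dimethyl-9-methylidene-6-[(trimethylsilyl)oxy]dodeca-1,11-diene-5,8-dione
Product: 20 (2S,6R,7Z)-6-hydroxy-2,8-dimethyl-5-methylidene-2-[(trimethylsilyl)oxy]cyclodec-7-ene-1,4-dione
Conditions: second-generation Hoveyda–Grubbs catalyst (10 mol %), 1,4-benzoquinone, toluene, 80 °C, 1 mM
Reagents that add atoms: none
Why: Ring-closing metathesis of the vinyl and isopropenyl ends closes ring A, and the ten-membered ring with three further sp2 carbons is expected to take the less strained cis (Z) C4=C5 geometry.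

Step 12
Reactants: 20 (2S,6R,7Z)-6-hydroxy-2,8-dimethyl-5-methylidene-2-[(trimethylsilyl)oxy]cyclodec-7-ene-1,4-dione; 18 2-[(acetyloxy)methyl]prop-2-enoic acid
Product: 22 (1R,2Z,7S)-3,7-dimethyl-10-methylidene-6,9-dioxo-7-[(trimethylsilyl)oxy]cyclodec-2-en-1-yl 2-[(acetyloxy)methyl]prop-2-enoate, via acid chloride 21 (not isolated)
Conditions: 18, (COCl)2, DMF (cat.), CH2Cl2, 0 °C; then 20, 2,6-lutidine, CH2Cl2, −20 °C to rt
Reagents that add atoms: none
Why: Esterification through the acid chloride acylates the only free hydroxyl (C6), and the hindered non-nucleophilic base avoids SN2′ attack on the allylic acetate.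

Step 13
Reactants: 22 (1R,2Z,7S)-3,7-dimethyl-10-methylidene-6,9-dioxo-7-[(trimethylsilyl)oxy]cyclodec-2-en-1-yl 2-[(acetyloxy)methyl]prop-2-enoate
Product: 23 (1R,2Z,7S,9S)-9-hydroxy-3,7-dimethyl-10-methylidene-6-oxo-7-[(trimethylsilyl)oxy]cyclodec-2-en-1-yl 2-[(acetyloxy)methyl]prop-2-enoate
Conditions: (R)-2-methyl-CBS-oxazaborolidine (0.5 equiv), catecholborane, toluene, −78 °C; MeOH, aq. NaHCO3
Reagents that add atoms: none
Why: Corey–Bakshi–Shibata reduction with the alkenyl group as the large substituent gives the 8S allylic alcohol under reagent control, while the hindered C1 ketone next to the silyloxy quaternary carbon and the esters are not reduced.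

Step 14
Reactants: 23 (1R,2Z,7S,9S)-9-hydroxy-3,7-dimethyl-10-methylidene-6-oxo-7-[(trimethylsilyl)oxy]cyclodec-2-en-1-yl 2-[(acetyloxy)methyl]prop-2-enoate
Product: 24 [(4S,6S,10Z,11aR)-4-hydroxy-6,10-dimethyl-2,7-dioxo-6-[(trimethylsilyl)oxy]-2,4,5,6,7,8,9,11a-octahydrocyclodeca[b]furan-3-yl]methyl acetate
Conditions: second-generation Hoveyda–Grubbs catalyst (15 mol %), toluene, 100 °C, 2 mM, argon sparge
Reagents that add atoms: none
Why: Ring-closing metathesis of the acrylate with the exocyclic methylene forms the tetrasubstituted C7=C11 alkene and with it ring B, the ring alkene being inert.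

Step 15
Reactants: 24 [(4S,6S,10Z,11aR)-4-hydroxy-6,10-dimethyl-2,7-dioxo-6-[(trimethylsilyl)oxy]-2,4,5,6,7,8,9,11a-octahydrocyclodeca[b]furan-3-yl]methyl acetate
Product: 25 (4S,6S,10Z,11aR)-3-[(acetyloxy)methyl]-6,10-dimethyl-2,7-dioxo-6-[(trimethylsilyl)oxy]-2,4,5,6,7,8,9,11a-octahydrocyclodeca[b]furan-4-yl 2-methylprop-2-enoate
Conditions: methacrylic anhydride, Et3N, DMAP (cat.), CH2Cl2, 0 °C
Reagents that add atoms: methacrylic anhydride, C=C(C)C(=O)OC(=O)C(C)=C
Why: DMAP-catalysed acylation of the secondary C8 alcohol installs the methacrylate with retention and only after both metatheses, so it cannot compete in them.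

Step 16
Reactants: 25 (4S,6S,10Z,11aR)-3-[(acetyloxy)methyl]-6,10-dimethyl-2,7-dioxo-6-[(trimethylsilyl)oxy]-2,4,5,6,7,8,9,11a-octahydrocyclodeca[b]furan-4-yl 2-methylprop-2-enoate
Product: 27 (4S,6S,10Z,11aR)-6-(acetyloxy)-3-[(acetyloxy)methyl]-6,10-dimethyl-2,7-dioxo-2,4,5,6,7,8,9,11a-octahydrocyclodeca[b]furan-4-yl 2-methylprop-2-enoate, via tertiary alcohol 26 (not isolated)
Conditions: HF·pyridine, THF, 0 °C; evaporate; then Ac2O, Sc(OTf)3 (5 mol %), MeCN, −20 °C
Reagents that add atoms: acetic anhydride, CC(=O)OC(C)=O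
Why: Desilylation followed by Sc(OTf)3-catalysed acetylation of the tertiary α-ketol gives the C10 acetate without base, so the epimerisable C6 centre is not disturbed.

**Compound list**

1 | 3,3-dimethoxybutan-2-one | CC(=O)C(C)(OC)OC | starting material
2 | 3-bromo-2-methylprop-1-ene | C=C(C)CBr | starting material
3 | lithium 3,3-dimethoxybut-1-en-2-olate | [Li+].C=C([O-])C(C)(OC)OC | intermediate
4 | 2,2-dimethoxy-6-methylhept-6-en-3-one | COC(C)(OC)C(=O)CCC(C)=C | intermediate
5 | 6-methylhept-6-ene-2,3-dione | CC(=O)C(=O)CCC(C)=C | intermediate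
6 | S-ethyl ethanethioate | CCSC(C)=O | starting material
7 | lithium 1-(ethylsulfanyl)ethen-1-olate | [Li+].C=C([O-])SCC | intermediate
8 | {[1-(ethylsulfanyl)ethenyl]oxy}(trimethyl)silane | C=C(O[Si](C)(C)C)SCC | intermediate
9 | S-ethyl (3S)-3,7-dimethyl-4-oxo-3-[(trimethylsilyl)oxy]oct-7-enethioate | CCSC(=O)C[C@](C)(O[Si](C)(C)C)C(=O)CCC(C)=C | intermediate
10 | ethynyl(trimethyl)silane | C#C[Si](C)(C)C | starting material
11 | prop-2-enal | C=CC=O | starting material
12 | lithium (trimethylsilyl)acetylide | [Li+].[C-]#C[Si](C)(C)C | intermediate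
13 | rac-5-(trimethylsilyl)pent-1-en-4-yn-3-ol | C=CC(O)C#C[Si](C)(C)C | intermediate
14 | (3R)-5-(trimethylsilyl)pent-1-en-4-yn-3-yl acetate | C[Si](C)(C)C#C[C@H](OC(C)=O)C=C | intermediate
15 | (3R)-pent-1-en-4-yn-3-ol | C#C[C@H](O)C=C | intermediate
16 | (3R)-2-(tributylstannyl)penta-1,4-dien-3-ol | C=C([Sn](CCCC)(CCCC)CCCC)[C@H](O)C=C | intermediate
17 | 2-(bromomethyl)prop-2-enoic acid | OC(=O)C(=C)CBr | starting material
18 | 2-[(acetyloxy)methyl]prop-2-enoic acid | CC(=O)OCC(=C)C(O)=O | intermediate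
19 | (6S,10R)-10-hydroxy-2,6-dimethyl-9-methylidene-6-[(trimethylsilyl)oxy]dodeca-1,11-diene-5,8-dione | O=C(C[C@](C)(O[Si](C)(C)C)C(=O)CCC(C)=C)C(=C)[C@H](O)C=C | intermediate
20 | (2S,6R,7Z)-6-hydroxy-2,8-dimethyl-5-methylidene-2-[(trimethylsilyl)oxy]cyclodec-7-ene-1,4-dione | O=C1C[C@](C)(O[Si](C)(C)C)C(=O)CC/C(C)=C\[C@@H](O)C1=C | intermediate
21 | 2-[(acetyloxy)methyl]prop-2-enoyl chloride | CC(=O)OCC(=C)C(Cl)=O | intermediate
22 | (1R,2Z,7S)-3,7-dimethyl-10-methylidene-6,9-dioxo-7-[(trimethylsilyl)oxy]cyclodec-2-en-1-yl 2-[(acetyloxy)methyl]prop-2-enoate | O=C1C[C@](C)(O[Si](C)(C)C)C(=O)CC/C(C)=C\[C@@H](OC(=O)C(=C)COC(C)=O)C1=C | intermediate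
23 | (1R,2Z,7S,9S)-9-hydroxy-3,7-dimethyl-10-methylidene-6-oxo-7-[(trimethylsilyl)oxy]cyclodec-2-en-1-yl 2-[(acetyloxy)methyl]prop-2-enoate | O[C@H]1C[C@](C)(O[Si](C)(C)C)C(=O)CC/C(C)=C\[C@@H](OC(=O)C(=C)COC(C)=O)C1=C | intermediate
24 | [(4S,6S,10Z,11aR)-4-hydroxy-6,10-dimethyl-2,7-dioxo-6-[(trimethylsilyl)oxy]-2,4,5,6,7,8,9,11a-octahydrocyclodeca[b]furan-3-yl]methyl acetate | O[C@H]1C[C@](C)(O[Si](C)(C)C)C(=O)CC/C(C)=C\[C@H]2OC(=O)C(COC(C)=O)=C12 | intermediate
25 | (4S,6S,10Z,11aR)-3-[(acetyloxy)methyl]-6,10-dimethyl-2,7-dioxo-6-[(trimethylsilyl)oxy]-2,4,5,6,7,8,9,11a-octahydrocyclodeca[b]furan-4-yl 2-methylprop-2-enoate | C=C(C)C(=O)O[C@H]1C[C@](C)(O[Si](C)(C)C)C(=O)CC/C(C)=C\[C@H]2OC(=O)C(COC(C)=O)=C12 | intermediate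
26 | (4S,6S,10Z,11aR)-3-[(acetyloxy)methyl]-6-hydroxy-6,10-dimethyl-2,7-dioxo-2,4,5,6,7,8,9,11a-octahydrocyclodeca[b]furan-4-yl 2-methylprop-2-enoate | C=C(C)C(=O)O[C@H]1C[C@](C)(O)C(=O)CC/C(C)=C\[C@H]2OC(=O)C(COC(C)=O)=C12 | intermediate
27 | (4S,6S,10Z,11aR)-6-(acetyloxy)-3-[(acetyloxy)methyl]-6,10-dimethyl-2,7-dioxo-2,4,5,6,7,8,9,11a-octahydrocyclodeca[b]furan-4-yl 2-methylprop-2-enoate (CNP0115165.3) | C=C(C)C(=O)O[C@H]1C[C@](C)(OC(C)=O)C(=O)CC/C(C)=C\[C@H]2OC(=O)C(COC(C)=O)=C12 | target

**Totals**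
- Total step count: 16.
- Longest linear sequence: 11 steps (5, 6, 7, 8, 10, 11, 12, 13, 14, 15, 16).

**Three steps most likely to fail**

Step 11 (ten-membered ring by metathesis; risks are oligomers, an E/Z mixture, or isomerisation of the allylic alcohol). The fallback sets out from 16 and comes back at 20, replacing steps 1, 2, 4, 10 and 11; it fixes the Z alkene in a small temporary ring and closes ring A at C7–C8 instead. Stannane 16 is esterified with commercial 4-methylpent-4-enoic acid (DIC, DMAP) to the dienyl ester F1. Ring-closing metathesis with second-generation Grubbs catalyst then gives the seven-membered lactone F2, in which the ring can only hold the cis C4=C5 alkene. 1-Ethoxyvinyllithium opens the lactone at the future C1 to the hydroxy enol-ether ketone F3, and oxalic acid on wet silica hydrolyses the enol ether to the 1,2-diketone F4. The Cu(OTf)2/(S,S)-tBu-box aldol with 8, as in step 4, gives the seco thioester F5. An intramolecular thioester–stannane coupling (Pd2(dba)3, P(2-furyl)3, CuO2PPh2, THF, 1 mM) then forms the C7–C8 bond and delivers 20.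

Step 14 (tetrasubstituted alkene by metathesis between two 1,1-disubstituted alkenes on a crowded macrocycle). The fallback sets out from 20 and comes back at 24; it uses relay metathesis so that the catalyst is carried onto C11 intramolecularly. tert-Butyl acrylate and hex-5-enal (DABCO) give the Baylis–Hillman alcohol F6. Acetylation followed by DABCO-mediated SN2′ transposition gives the rearranged primary allylic acetate F7, and TFA frees the relay acid F8. Alcohol 20 is acylated with F8 as in step 12 to the relay ester F9, and (R)-CBS reduction as in step 13 gives the relay alcohol F10. Second-generation Grubbs catalyst engages the terminal alkene of F10, expels cyclopentene to leave the carbene on C11, and this closes onto the exocyclic methylene to give 24.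

Step 10 (coupling of a hindered α-stannyl allylic alcohol with an S-alkyl thioester). The fallback sets out from 16 (with 9) and comes back at 19; it swaps the copper-mediated stannane coupling for a more nucleophilic organozinc. Stannane 16 is deprotonated with MeLi and undergoes tin–lithium exchange with n-BuLi (THF, −78 °C) to the dilithio species F11. ZnCl2 converts it to the alkenylzinc F12, which is coupled with thioester 9 under Fukuyama conditions (PdCl2(PPh3)2, THF/toluene, rt). The organozinc does not add to the C1 ketone, and aqueous NH4Cl work-up gives 19.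

Further compounds

F1 | step 11 | (3R)-2-(tributylstannyl)penta-1,4-dien-3-yl 4-methylpent-4-enoate | C=C(C)CCC(=O)O[C@H](C=C)C(=C)[Sn](CCCC)(CCCC)CCCC
F2 | step 11 | (7R)-5-methyl-7-[1-(tributylstannyl)ethenyl]-4,7-dihydrooxepin-2(3H)-one | O=C1CCC(C)=C[C@H](C(=C)[Sn](CCCC)(CCCC)CCCC)O1
F3 | step 11 | (6Z,8R)-2-ethoxy-8-hydroxy-6-methyl-9-(tributylstannyl)deca-1,6,9-trien-3-one | C=C(OCC)C(=O)CC/C(C)=C\[C@@H](O)C(=C)[Sn](CCCC)(CCCC)CCCC
F4 | step 11 | (6Z,8R)-8-hydroxy-6-methyl-9-(tributylstannyl)deca-6,9-diene-2,3-dione | CC(=O)C(=O)CC/C(C)=C\[C@@H](O)C(=C)[Sn](CCCC)(CCCC)CCCC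
F5 | step 11 | S-ethyl (3S,7Z,9R)-9-hydroxy-3,7-dimethyl-4-oxo-10-(tributylstannyl)-3-[(trimethylsilyl)oxy]undeca-7,10-dienethioate | CCSC(=O)C[C@](C)(O[Si](C)(C)C)C(=O)CC/C(C)=C\[C@@H](O)C(=C)[Sn](CCCC)(CCCC)CCCC
F6 | step 14 | tert-butyl 3-hydroxy-2-methylideneoct-7-enoate | C=CCCCC(O)C(=C)C(=O)OC(C)(C)C
F7 | step 14 | tert-butyl (2E)-2-[(acetyloxy)methyl]octa-2,7-dienoate | C=CCCC/C=C(\COC(C)=O)C(=O)OC(C)(C)C
F8 | step 14 | (2E)-2-[(acetyloxy)methyl]octa-2,7-dienoic acid | C=CCCC/C=C(\COC(C)=O)C(O)=O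
F9 | step 14 | (1R,2Z,7S)-3,7-dimethyl-10-methylidene-6,9-dioxo-7-[(trimethylsilyl)oxy]cyclodec-2-en-1-yl (2E)-2-[(acetyloxy)methyl]octa-2,7-dienoate | O=C1C[C@](C)(O[Si](C)(C)C)C(=O)CC/C(C)=C\[C@@H](OC(=O)C(/COC(C)=O)=C/CCCC=C)C1=C
F10 | step 14 | (1R,2Z,7S,9S)-9-hydroxy-3,7-dimethyl-10-methylidene-6-oxo-7-[(trimethylsilyl)oxy]cyclodec-2-en-1-yl (2E)-2-[(acetyloxy)methyl]octa-2,7-dienoate | O[C@H]1C[C@](C)(O[Si](C)(C)C)C(=O)CC/C(C)=C\[C@@H](OC(=O)C(/COC(C)=O)=C/CCCC=C)C1=C
F11 | step 10 | lithium (3R)-2-lithiopenta-1,4-dien-3-olate | C=C([Li])[C@H](O[Li])C=C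
F12 | step 10 | chlorozinc (3R)-2-(chlorozincio)penta-1,4-dien-3-olate | C=C([Zn]Cl)[C@H](O[Zn]Cl)C=C
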